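**Retrosynthetic overview**

- The target is (R)-α-tocotrienol: a chroman (benzene ring A fused to dihydropyran ring B, quaternary C2) carrying an all-E C16 chain, numbered C1' (on C2) to C12'.
- Enabling feature: the chain is a skipped 1,5-diene in which C6' is an unbranched CH2 homoallylic to C3'=C4', and C7' is the H-bearing end of C7'=C8'. C5'–C6' can therefore be carried one oxidation level higher, as a terminal vinyl group conjugated with C3'=C4' (the only alkene that 9-BBN-H attacks), and C7' as an (E)-alkenyl iodide.
- Key disconnection C6'–C7': one-flask diene hydroboration/B-alkyl Suzuki–Miyaura coupling of a dienyl chroman with (E)-1-iodo-2,6-dimethylhepta-1,5-diene, itself made by alkyne methylalumination/iodination.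
- Second disconnection C2'–C3': the same operation one round earlier, joining a 2-vinylchroman to (E)-1-iodo-2-methylbuta-1,3-diene, which hands on the new terminal vinyl group.
- No ring is formed in the route. Rings A and B and the C2 configuration come from (S)-Trolox, whose carboxyl carbon becomes C1'; the descriptor changes from S to R at the first coupling through CIP ranking only.

Key step: step 11

Remark: commercial (S)-Trolox is assumed to be enantiomerically pure enough to serve as the only source of chirality. C2 is quaternary and no bond to it is broken anywhere in the route.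

**Step 1**
Reactants: 1 5-bromo-2-methylpent-2-ene
Product: 2 6-methylhept-5-en-1-yne
Conditions: LiC≡CH·H2NCH2CH2NH2, DMSO, 0 °C to rt
Reagents that add atoms: lithium acetylide (ethylenediamine complex), [Li]C#C.NCCN
Why: SN2 alkylation of lithium acetylide by an unhindered primary bromide in a dipolar aprotic solvent is a standard terminal alkyne synthesis, and the trisubstituted alkene is inert to it.

**Step 2**
Reactants: 2 6-methylhept-5-en-1-yne
Product: 4 (1E)-1-iodo-2,6-dimethylhepta-1,5-diene, via alkenyldimethylalane 3 (not isolated)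
Conditions: Me3Al (2 equiv), Cp2ZrCl2 (0.2 equiv), CH2Cl2, 0 °C to rt; then I2, THF, −30 to 0 °C
Reagents that add atoms: trimethylaluminium, C[Al](C)C; iodine, II
Why: Zirconium-catalysed methylalumination (Negishi carboalumination) adds CH3 and Al syn across the terminal alkyne with aluminium on the CH end, leaves the isolated trisubstituted alkene alone, and iodinolysis of the C–Al bond goes with retention, so the C8' methyl group and the 7'E geometry are set here.

**Step 3**
Reactants: 5 prop-2-yn-1-ol
Product: 7 (2E)-3-iodo-2-methylprop-2-en-1-ol, via alkenylalane alkoxide 6 (not isolated)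
Conditions: Me3Al (3 equiv), Cp2ZrCl2 (0.25 equiv), CH2Cl2, 0 °C to rt; then I2, THF, −30 to 0 °C; aq potassium sodium tartrate
Reagents that add atoms: trimethylaluminium, C[Al](C)C; iodine, II
Why: After the hydroxyl group is masked in the flask as its dimethylaluminium alkoxide, the same Negishi carboalumination/iodinolysis delivers CH3 and I syn, which sets the later 3'E geometry and the C4' methyl group.

**Step 4**
Reactants: 7 (2E)-3-iodo-2-methylprop-2-en-1-ol
Product: 8 (2E)-3-iodo-2-methylprop-2-enal
Conditions: MnO2 (activated, excess), CH2Cl2, rt, dark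
Reagents that add atoms: none
Why: MnO2 oxidation of an allylic alcohol should stop at the enal and touch neither the alkene geometry nor the C–I bond.

**Step 5**
Reactants: 8 (2E)-3-iodo-2-methylprop-2-enal
Product: 9 (1E)-1-iodo-2-methylbuta-1,3-diene
Conditions: Ph3PCH3Br, NaN(SiMe3)2, THF, 0 °C; then 8, −78 to 0 °C; product kept cold and dark as a pentane/Et2O solution
Reagents that add atoms: methyltriphenylphosphonium bromide, C[P+](c1ccccc1)(c1ccccc1)c1ccccc1.[Br-]
Why: Wittig methylenation with the non-stabilised ylide turns CHO into the terminal vinyl group, and with an amide base no alkyllithium is present that could exchange the iodide or disturb the existing E alkene.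

**Step 6**
Reactants: 10 (2S)-6-hydroxy-2,5,7,8-tetramethylchroman-2-carboxylic acid ((S)-Trolox)
Product: 11 methyl (2S)-6-hydroxy-2,5,7,8-tetramethylchroman-2-carboxylate
Conditions: MeOH, H2SO4 (cat.), reflux
Reagents that add atoms: methanol, CO
Why: Fischer esterification is safe here because the quaternary C2 has no α-hydrogen and cannot epimerise.

**Step 7**
Reactants: 11 methyl (2S)-6-hydroxy-2,5,7,8-tetramethylchroman-2-carboxylate
Product: 12 methyl (2S)-6-(tert-butyldimethylsilyloxy)-2,5,7,8-tetramethylchroman-2-carboxylate
Conditions: TBSCl, imidazole, DMF, 50 °C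
Reagents that add atoms: tert-butyldimethylsilyl chloride, CC(C)(C)[Si](C)(C)Cl
Why: Imidazole-promoted silylation masks the oxidation-prone phenol, and the two flanking methyl groups should make this aryl silyl ether robust toward the hydride, ylide, borane and aqueous phosphate used later.

**Step 8**
Reactants: 12 methyl (2S)-6-(tert-butyldimethylsilyloxy)-2,5,7,8-tetramethylchroman-2-carboxylate
Product: 13 (2S)-6-(tert-butyldimethylsilyloxy)-2,5,7,8-tetramethylchroman-2-carbaldehyde
Conditions: i-Bu2AlH (1.1 equiv), toluene, −78 °C; then MeOH, aq potassium sodium tartrate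
Reagents that add atoms: none
Why: Partial ester reduction with i-Bu2AlH should stop at the aldehyde level, because the hindered α-alkoxy tetrahedral aluminium adduct persists at low temperature and collapses only on work-up.

**Step 9**
Reactants: 13 (2S)-6-(tert-butyldimethylsilyloxy)-2,5,7,8-tetramethylchroman-2-carbaldehyde
Product: 14 (2S)-6-(tert-butyldimethylsilyloxy)-2,5,7,8-tetramethyl-2-vinylchroman
Conditions: Ph3PCH3Br, NaN(SiMe3)2, THF, 0 °C to rt
Reagents that add atoms: methyltriphenylphosphonium bromide, C[P+](c1ccccc1)(c1ccccc1)c1ccccc1.[Br-]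
Why: Wittig methylenation of a non-enolisable aldehyde gives C1'=C2' as a terminal vinyl group without any risk to C2.

**Step 10**
Reactants: 14 (2S)-6-(tert-butyldimethylsilyloxy)-2,5,7,8-tetramethyl-2-vinylchroman; 9 (1E)-1-iodo-2-methylbuta-1,3-diene
Product: 16 (2R)-6-(tert-butyldimethylsilyloxy)-2,5,7,8-tetramethyl-2-[(3E)-4-methylhexa-3,5-dienyl]chroman, via B-alkyl-9-BBN borane 15 (not isolated)
Conditions: 9-BBN-H (1.05 equiv), THF, 0 °C to rt; then 3 M aq K3PO4; then 9, PdCl2(dppf) (5 mol %), AsPh3 (10 mol %), DMF, rt, argon (dppf = 1,1'-bis(diphenylphosphino)ferrocene)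
Reagents that add atoms: 9-borabicyclo[3.3.1]nonane (9-BBN-H), B1C2CCCC1CCC2 (boron and its bicycle appear in 15 only; 16 keeps just its hydrogen)
Why: In this one-flask hydroboration/B-alkyl Suzuki–Miyaura coupling, 9-BBN-H puts boron on the terminal C2' (γ to the ring oxygen, so no β-elimination can open ring B), and the alkenyl iodide couples with retention, which forms C2'–C3' with 3'E geometry.

**Step 11**
Reactants: 16 (2R)-6-(tert-butyldimethylsilyloxy)-2,5,7,8-tetramethyl-2-[(3E)-4-methylhexa-3,5-dienyl]chroman; 4 (1E)-1-iodo-2,6-dimethylhepta-1,5-diene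
Product: 18 (2R)-6-(tert-butyldimethylsilyloxy)-2,5,7,8-tetramethyl-2-[(3E,7E)-4,8,12-trimethyltrideca-3,7,11-trienyl]chroman, via homoallylic B-alkyl-9-BBN borane 17 (not isolated)
Conditions: 9-BBN-H (1.05 equiv), THF, 0 °C to rt; then 3 M aq K3PO4; then 4, PdCl2(dppf) (5 mol %), AsPh3 (10 mol %), DMF, rt, argon
Reagents that add atoms: 9-borabicyclo[3.3.1]nonane (9-BBN-H), B1C2CCCC1CCC2 (boron and its bicycle appear in 17 only; 18 keeps just its hydrogen)
Why: 9-BBN-H adds its B–H bond syn and anti-Markovnikov, through a four-centre transition state, to the only monosubstituted alkene of 16 (C5'=C6'), which places boron on the terminal C6', leaves the trisubstituted C3'=C4' bond untouched for steric reasons and gives the homoallylic borane 17. Aqueous phosphate converts 17 into a borate, zerovalent palladium formed from PdCl2(dppf) inserts into the C7'–I bond of 4, the primary alkyl group alone is transferred from boron (the two bridgehead B–C bonds of the bicycle do not migrate), and reductive elimination forms C6'–C7'. The closest known reaction type is the one-flask hydroboration/B-alkyl Suzuki–Miyaura coupling of terminal alkenes with (E)-alkenyl iodides, and selective monohydroboration of the vinyl end of a 1,3-diene beside trisubstituted alkenes is the standard entry to homoallylic terpenoid building blocks. No ring is closed and no stereocentre is made: C2 is a remote spectator, the 3'E geometry is carried in with 16 and the 7'E geometry with 4, because oxidative addition, transmetalation and reductive elimination all keep the alkene configuration. Two selectivities are needed: site selectivity among the alkenes, secured by the substitution pattern (one CH=CH2 against trisubstituted alkenes), by one equivalent of a bulky borane and by destroying leftover B–H with the aqueous base before 4 is added; and coupling faster than β-hydride elimination of the homoallylpalladium species back to 16, secured by the wide bite angle of dppf and fast borate transmetalation at room temperature. In one operation the step turns the sp2 carbon C6' into the sp3 nucleophile, removes the activating boron again, adds nine of the sixteen chain carbons and completes the skipped all-E triene with no later redox or functional-group correction.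

**Step 12**
Reactants: 18 (2R)-6-(tert-butyldimethylsilyloxy)-2,5,7,8-tetramethyl-2-[(3E,7E)-4,8,12-trimethyltrideca-3,7,11-trienyl]chroman
Product: 19 (2R)-2,5,7,8-tetramethyl-2-[(3E,7E)-4,8,12-trimethyltrideca-3,7,11-trienyl]chroman-6-ol ((R)-α-tocotrienol)
Conditions: Bu4NF, AcOH, THF, 0 °C to rt, argon
Reagents that add atoms: none
Why: Fluoride-induced cleavage of the aryl silyl ether is neutral toward the three alkenes and C2, and the acetic acid buffer protonates the phenoxide at once so that it should not be oxidised by traces of air.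

**Compound list**

| No. | Name | SMILES | Role |
|---|---|---|---|
| 1 | 5-bromo-2-methylpent-2-ene | CC(C)=CCCBr | starting material |
| 2 | 6-methylhept-5-en-1-yne | C#CCCC=C(C)C | intermediate |
| 3 | [(1E)-2,6-dimethylhepta-1,5-dienyl]dimethylalane | CC(C)=CCC/C(C)=C/[Al](C)C | intermediate |
| 4 | (1E)-1-iodo-2,6-dimethylhepta-1,5-diene | CC(C)=CCC/C(C)=C/I | intermediate |
| 5 | prop-2-yn-1-ol | C#CCO | starting material |
| 6 | dimethylaluminium (2E)-3-(dimethylalumanyl)-2-methylprop-2-en-1-olate | C[Al](C)OC/C(C)=C/[Al](C)C | intermediate |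
| 7 | (2E)-3-iodo-2-methylprop-2-en-1-ol | OC/C(C)=C/I | intermediate |
| 8 | (2E)-3-iodo-2-methylprop-2-enal | O=C/C(C)=C/I | intermediate |
| 9 | (1E)-1-iodo-2-methylbuta-1,3-diene | C=C/C(C)=C/I | intermediate |
| 10 | (2S)-6-hydroxy-2,5,7,8-tetramethylchroman-2-carboxylic acid, (S)-Trolox | OC(=O)[C@]1(C)CCc2c(C)c(O)c(C)c(C)c2O1 | starting material |
| 11 | methyl (2S)-6-hydroxy-2,5,7,8-tetramethylchroman-2-carboxylate | COC(=O)[C@]1(C)CCc2c(C)c(O)c(C)c(C)c2O1 | intermediate |
| 12 | methyl (2S)-6-(tert-butyldimethylsilyloxy)-2,5,7,8-tetramethylchroman-2-carboxylate | COC(=O)[C@]1(C)CCc2c(C)c(O[Si](C)(C)C(C)(C)C)c(C)c(C)c2O1 | intermediate |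
| 13 | (2S)-6-(tert-butyldimethylsilyloxy)-2,5,7,8-tetramethylchroman-2-carbaldehyde | O=C[C@]1(C)CCc2c(C)c(O[Si](C)(C)C(C)(C)C)c(C)c(C)c2O1 | intermediate |
| 14 | (2S)-6-(tert-butyldimethylsilyloxy)-2,5,7,8-tetramethyl-2-vinylchroman | C=C[C@]1(C)CCc2c(C)c(O[Si](C)(C)C(C)(C)C)c(C)c(C)c2O1 | intermediate |
| 15 | 9-{2-[(2R)-6-(tert-butyldimethylsilyloxy)-2,5,7,8-tetramethylchroman-2-yl]ethyl}-9-borabicyclo[3.3.1]nonane | B1(CC[C@]3(C)CCc4c(C)c(O[Si](C)(C)C(C)(C)C)c(C)c(C)c4O3)C2CCCC1CCC2 | intermediate |
| 16 | (2R)-6-(tert-butyldimethylsilyloxy)-2,5,7,8-tetramethyl-2-[(3E)-4-methylhexa-3,5-dienyl]chroman | C=C/C(C)=C/CC[C@]1(C)CCc2c(C)c(O[Si](C)(C)C(C)(C)C)c(C)c(C)c2O1 | intermediate |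
| 17 | 9-{(3E)-6-[(2R)-6-(tert-butyldimethylsilyloxy)-2,5,7,8-tetramethylchroman-2-yl]-3-methylhex-3-enyl}-9-borabicyclo[3.3.1]nonane | B1(CC/C(C)=C/CC[C@]3(C)CCc4c(C)c(O[Si](C)(C)C(C)(C)C)c(C)c(C)c4O3)C2CCCC1CCC2 | intermediate |
| 18 | (2R)-6-(tert-butyldimethylsilyloxy)-2,5,7,8-tetramethyl-2-[(3E,7E)-4,8,12-trimethyltrideca-3,7,11-trienyl]chroman | CC(C)=CCC/C(C)=C/CC/C(C)=C/CC[C@]1(C)CCc2c(C)c(O[Si](C)(C)C(C)(C)C)c(C)c(C)c2O1 | intermediate |
| 19 | (2R)-2,5,7,8-tetramethyl-2-[(3E,7E)-4,8,12-trimethyltrideca-3,7,11-trienyl]chroman-6-ol, (R)-α-tocotrienol | CC(C)=CCC/C(C)=C/CC/C(C)=C/CC[C@]1(C)CCc2c(C)c(O)c(C)c(C)c2O1 | target |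

**Step count**

- Total step count: 12, in three branches of 2, 3 and 4 steps followed by 3 common steps.
- Longest linear sequence: 7 steps (steps 6 to 12).

**Steps most likely to fail**

1. **Step 11.**
   - What may go wrong: loss of site selectivity in the hydroboration (boron delivered to the internal diene carbon, or a second hydroboration), and β-hydride elimination or protodeboronation outrunning transmetalation.
   - Fallback, from 16 back to 18: the union is changed from an in-flask borane to a purified, halide-derived organozinc, a Negishi homoallyl–alkenyl coupling. Compound 16 is hydroborated as before and borane 17 is oxidised (NaBO3·4H2O, THF/H2O, rt) to the homoallylic alcohol F1, which can be freed from regioisomers by chromatography. I2, PPh3 and imidazole in CH2Cl2 convert it into the homoallylic iodide F2. Zinc dust and LiCl in THF insert to give the homoallylzinc iodide F3. This is coupled with 4 under PdCl2(dppf) catalysis in THF at rt to give 18.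

2. **Step 10.**
   - What may go wrong: Heck-type self-condensation and evaporative loss of the small iododiene, and hydroboration of its vinyl group by leftover B–H.
   - Fallback, from 14 and 7 back to 16: the diene is built only after the coupling. Borane 15 made from 14 is coupled under the same palladium conditions with the non-volatile iodo alcohol 7 to give the allylic alcohol F4. MnO2 in CH2Cl2 gives the enal F5. Wittig methylenation (Ph3PCH3Br, NaN(SiMe3)2, THF) then gives 16. Steps 4 and 5 are then not needed.

3. **Step 8.**
   - What may go wrong: over-reduction past the aldehyde stage if the tetrahedral adduct collapses early.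
   - Fallback, from 12 back to 13: a two-stage redox detour. LiAlH4 in Et2O at 0 °C reduces 12 fully to the primary alcohol F6. A Parikh–Doering oxidation (SO3·pyridine, DMSO, Et3N, CH2Cl2, 0 °C), which does not harm the silyl ether or the electron-rich ring A, then returns 13.

**Further compounds**

F1 | step 11 | (3E)-6-[(2R)-6-(tert-butyldimethylsilyloxy)-2,5,7,8-tetramethylchroman-2-yl]-3-methylhex-3-en-1-ol | OCC/C(C)=C/CC[C@]1(C)CCc2c(C)c(O[Si](C)(C)C(C)(C)C)c(C)c(C)c2O1
F2 | step 11 | (2R)-6-(tert-butyldimethylsilyloxy)-2-[(3E)-6-iodo-4-methylhex-3-enyl]-2,5,7,8-tetramethylchroman | ICC/C(C)=C/CC[C@]1(C)CCc2c(C)c(O[Si](C)(C)C(C)(C)C)c(C)c(C)c2O1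
F3 | step 11 | {(3E)-6-[(2R)-6-(tert-butyldimethylsilyloxy)-2,5,7,8-tetramethylchroman-2-yl]-3-methylhex-3-enyl}zinc iodide | I[Zn]CC/C(C)=C/CC[C@]1(C)CCc2c(C)c(O[Si](C)(C)C(C)(C)C)c(C)c(C)c2O1
F4 | step 10 | (2E)-5-[(2R)-6-(tert-butyldimethylsilyloxy)-2,5,7,8-tetramethylchroman-2-yl]-2-methylpent-2-en-1-ol | OC/C(C)=C/CC[C@]1(C)CCc2c(C)c(O[Si](C)(C)C(C)(C)C)c(C)c(C)c2O1
F5 | step 10 | (2E)-5-[(2R)-6-(tert-butyldimethylsilyloxy)-2,5,7,8-tetramethylchroman-2-yl]-2-methylpent-2-enal | O=C/C(C)=C/CC[C@]1(C)CCc2c(C)c(O[Si](C)(C)C(C)(C)C)c(C)c(C)c2O1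
F6 | step 8 | [(2S)-6-(tert-butyldimethylsilyloxy)-2,5,7,8-tetramethylchroman-2-yl]methanol | OC[C@]1(C)CCc2c(C)c(O[Si](C)(C)C(C)(C)C)c(C)c(C)c2O1
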